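**Retrosynthetic overview**

1. Target 27 is an oxolane, O1–C2(4-hydroxyphenyl)–C3(2,4-dihydroxybenzoyl)–C4(4-hydroxybenzyl)–C5(2,4-dihydroxyphenyl), (2S,3S,4S,5R): 2,3-trans, 3,4-trans, 4,5-cis, 2,5-cis. The six phenols are carried as benzyl ethers and the ketone as a 1,3-dithiane.
2. The C5–aryl bond is cut first: arylzinc 23 plus anomeric sulfone 19 (kinetic arylation of an oxocarbenium ion), which leads back through the lactol to γ-lactone 15 with C5 at the acid oxidation level.
3. Key disconnection of 15: the C3–C(acyl) and C4–CH2Ar bonds are made in one pot from three components, lithiated aryl dithiane 13 (masked aroyl anion), (S)-butenolide 8 and benzylic bromide 12.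
4. Enabling feature: the ketone carbon sits on C3, which is β to C5 along C3–C4–C5–O1. With C5 raised to a lactone carbonyl, the C3=C4–C5(=O)–O1 butenolide makes C3 an electrophile for an umpoled aroyl unit, and the C2 aryl centre relays to C3, C4 and C5.
5. Ring order: the oxolane ring is closed first as a lactone (O1–C5, step 2, with C2 set by asymmetric transfer hydrogenation) and is never opened. The 1,3-dithiane is a temporary ring (formed in step 4, removed in step 10).

Key step: step 5

Remark: ring atoms are called O1, C2–C5 as in the target in all Why lines; systematic names of lactone-level intermediates use their own locants (carbonyl or anomeric carbon = C2, aryl-bearing carbon = C5). 4-(Benzyloxy)benzyl bromide and 2,4-bis(benzyloxy)benzaldehyde are taken as purchased.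

**Route**

Step 1
Reactants: 1 4-(4-hydroxyphenyl)-4-oxobutanoic acid; 2 benzyl bromide
Product: 3 benzyl 4-[4-(benzyloxy)phenyl]-4-oxobutanoate
Conditions: BnBr (2.3 equiv), K2CO3, DMF, 60 °C
Reagents that add atoms: benzyl bromide, BrCc1ccccc1
Why: Williamson-type double O-benzylation (SN2 of phenoxide and carboxylate on benzyl bromide) installs the phenol protecting group that is carried to the end and an ester that later leaves as benzyl alcohol; no stereocentre is formed.

Step 2
Reactants: 3 benzyl 4-[4-(benzyloxy)phenyl]-4-oxobutanoate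
Product: 5 (5S)-5-[4-(benzyloxy)phenyl]oxolan-2-one, via hydroxy ester 4 (not isolated)
Conditions: RuCl[(S,S)-TsDPEN](p-cymene) (1 mol %), HCO2H/Et3N (5:2), DMF, 40 °C; then PPTS (cat.), toluene, 50 °C
Reagents that add atoms: none
Why: Noyori asymmetric transfer hydrogenation of the aryl ketone with the (S,S)-TsDPEN ruthenium catalyst should give the (S)-benzylic alcohol (the facial sense known for aryl alkyl ketones), and the γ-hydroxy ester then lactonises under mild acid with loss of benzyl alcohol, which closes the oxolane ring and fixes the carbon that becomes C2.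

Step 3
Reactants: 5 (5S)-5-[4-(benzyloxy)phenyl]oxolan-2-one
Product: 8 (5S)-5-[4-(benzyloxy)phenyl]furan-2(5H)-one, via selenide 6 (not isolated), via selenoxide 7 (not isolated)
Conditions: LiN(i-Pr)2 (LDA, 1.1 equiv), THF, −78 °C; PhSeBr, −78 °C; then 30 % H2O2, AcOH (cat.), THF, 0 °C → rt
Reagents that add atoms: none
Why: α-selenenylation of the lactone enolate followed by selenoxide syn-elimination can only remove a ring β-hydrogen and so should give the endocyclic butenolide, while the aryl-bearing stereocentre is not involved and the weakly acidic oxidation medium avoids base-induced isomerisation of the product.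

Step 4
Reactants: 9 2,4-bis(benzyloxy)benzaldehyde; 10 propane-1,3-dithiol
Product: 11 2-[2,4-bis(benzyloxy)phenyl]-1,3-dithiane
Conditions: HS(CH2)3SH (1.1 equiv), BF3·OEt2 (0.2 equiv), CH2Cl2, 0 °C → rt
Reagents that add atoms: propane-1,3-dithiol, SCCCS
Why: Lewis acid-catalysed dithioacetalisation turns the aldehyde carbon into an acidic C–H carbon that can act as the masked aroyl anion, and the benzyl ethers tolerate catalytic BF3·OEt2 at 0 °C.

Step 5
Reactants: 11 2-[2,4-bis(benzyloxy)phenyl]-1,3-dithiane; 8 (5S)-5-[4-(benzyloxy)phenyl]furan-2(5H)-one; 12 4-(benzyloxy)benzyl bromide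
Product: 15 (3S,4S,5S)-3-[4-(benzyloxy)benzyl]-5-[4-(benzyloxy)phenyl]-4-{2-[2,4-bis(benzyloxy)phenyl]-1,3-dithian-2-yl}oxolan-2-one, via lithiated dithiane 13 (not isolated), via lithium enolate 14 (not isolated)
Conditions: 11 (1.1 equiv), n-BuLi (1.05 equiv), THF, −78 → −20 °C; then 8 in THF added slowly at −78 °C; then 12 (1.3 equiv), DMPU, −78 → −30 °C; aq. NH4Cl
Reagents that add atoms: 4-(benzyloxy)benzyl bromide, BrCc1ccc(OCc2ccccc2)cc1
Why: Deprotonation of 11 gives the soft, sulfur- and aryl-stabilised carbanion 13, a masked 2,4-bis(benzyloxy)benzoyl anion, which adds 1,4 to butenolide 8 at C3 to form the C3–C(acyl) bond and lithium enolate 14, and 14 is then C-benzylated at C4 by 12 in the same flask. The closest known reaction type is the tandem conjugate addition–enolate alkylation of 2-lithio-2-aryl-1,3-dithianes with butenolides and benzylic bromides used for trans-2,3-disubstituted butyrolactone lignans. No ring is closed: the oxolane ring is already present as the butenolide and only two exocyclic C–C bonds are made. The C3 stereocentre is controlled by the C2 aryl group, which blocks its own face so that 13 enters anti (2,3-trans), and the C4 stereocentre by the very bulky dithianyl group just installed at C3, which sends 12 to the opposite face (3,4-trans), so both new centres are relayed from the single centre of 8. The step needs 1,4- over 1,2-addition, which the delocalised anion in THF at −78 °C should secure, and addition faster than removal of the acidic C2–H of 8, which slow addition of 8 to a slight excess of 13 at −78 °C should secure because 8 is consumed before it can meet enolate 14 for long; C-alkylation of the lithium enolate by the reactive benzylic bromide is helped by DMPU.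

Step 6
Reactants: 15 (3S,4S,5S)-3-[4-(benzyloxy)benzyl]-5-[4-(benzyloxy)phenyl]-4-{2-[2,4-bis(benzyloxy)phenyl]-1,3-dithian-2-yl}oxolan-2-one
Product: 16 (3S,4S,5S)-3-[4-(benzyloxy)benzyl]-5-[4-(benzyloxy)phenyl]-4-{2-[2,4-bis(benzyloxy)phenyl]-1,3-dithian-2-yl}oxolan-2-ol (anomer mixture)
Conditions: i-Bu2AlH (DIBAL-H, 1.2 equiv), CH2Cl2, −78 °C; aq. KNaC4H4O6
Reagents that add atoms: none
Why: Partial reduction of a γ-lactone by i-Bu2AlH at −78 °C stops at the tetrahedral aluminate and gives the lactol on work-up; the dithiane and benzyl ethers are inert and the anomer mixture is inconsequential because C5 becomes planar again in steps 7 and 9.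

Step 7
Reactants: 16 the lactol of step 6; 17 benzenesulfinic acid
Product: 19 (3S,4S,5S)-3-[4-(benzyloxy)benzyl]-5-[4-(benzyloxy)phenyl]-4-{2-[2,4-bis(benzyloxy)phenyl]-1,3-dithian-2-yl}-2-(phenylsulfonyl)oxolane (anomer mixture), via oxocarbenium ion pair 18 (not isolated)
Conditions: PhSO2H (3 equiv), CaCl2 (powdered), CH2Cl2, rt
Reagents that add atoms: benzenesulfinic acid, O=S(O)c1ccccc1
Why: Acid-promoted anomeric substitution: the lactol is protonated and loses water to give the oxocarbenium benzenesulfinate ion pair 18, which collapses at sulfur to a stable 2-sulfonyl oxolane that can be re-ionised under mild Lewis acid.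

Step 8
Reactants: 20 4-bromobenzene-1,3-diol (4-bromoresorcinol); 2 benzyl bromide
Product: 21 2,4-bis(benzyloxy)-1-bromobenzene
Conditions: BnBr (2.3 equiv), K2CO3, DMF, 60 °C
Reagents that add atoms: benzyl bromide, BrCc1ccccc1
Why: Williamson etherification of both phenols gives the aryl bromide that carries the C5 aryl group; no stereocentre is formed.

Step 9
Reactants: 21 2,4-bis(benzyloxy)-1-bromobenzene; 19 the anomeric sulfone of step 7
Product: 25 2-[2,4-bis(benzyloxy)phenyl]-2-{(2S,3S,4S,5R)-4-[4-(benzyloxy)benzyl]-2-[4-(benzyloxy)phenyl]-5-[2,4-bis(benzyloxy)phenyl]oxolan-3-yl}-1,3-dithiane, via aryllithium 22 (not isolated), via arylzinc bromide 23 (not isolated), via oxocarbenium zincate ion pair 24 (not isolated)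
Conditions: 21 (3 equiv), n-BuLi, THF, −78 °C; ZnBr2, −78 → 0 °C; then 19, THF, 0 °C → rt
Reagents that add atoms: none
Why: Anomeric sulfone–organozinc coupling: the Lewis-acidic zinc of 23 binds the sulfonyl group and ionises 19 to contact ion pair 24, in which the oxocarbenium ion is paired with the aryl(bromo)zinc sulfinate, and the aryl group is then transferred irreversibly to C5 by inside attack on the envelope in which the C2 aryl, C3 dithianyl and C4 benzyl groups are all pseudo-equatorial, that is anti to the bulky C3 substituent and syn to the C4 benzyl group, which should set (5R) with the 4,5-cis and 2,5-cis relations under kinetic control, the sense expected from the inside-attack model for five-membered-ring oxocarbenium ions.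

Step 10
Reactants: 25 the dithiane of step 9
Product: 26 [2,4-bis(benzyloxy)phenyl]{(2S,3S,4S,5R)-4-[4-(benzyloxy)benzyl]-2-[4-(benzyloxy)phenyl]-5-[2,4-bis(benzyloxy)phenyl]oxolan-3-yl}methanone
Conditions: MeI (excess), CaCO3, MeCN/H2O (9:1), 45 °C
Reagents that add atoms: water, O
Why: Alkylative dithiane hydrolysis: S-methylation gives a sulfonium ion that opens to an aryl-stabilised thionium ion and is hydrolysed under CaCO3 buffering, which should leave the benzyl ethers and the two benzylic ring C–O bonds alone, and C3, now α to the ketone, already has the thermodynamically preferred trans relation to both neighbours.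

Step 11
Reactants: 26 the hexabenzyl ketone of step 10
Product: 27 (2,4-dihydroxyphenyl)[(2S,3S,4S,5R)-5-(2,4-dihydroxyphenyl)-4-(4-hydroxybenzyl)-2-(4-hydroxyphenyl)oxolan-3-yl]methanone
Conditions: H2 (1 atm), Pd/C (10 wt %), EtOAc/MeOH (1:1), rt, stopped at full debenzylation
Reagents that add atoms: none
Why: Hydrogenolysis of the six aryl benzyl ethers on Pd/C under neutral conditions is much faster than cleavage of the benzylic C–O bonds of the ring or reduction of the electron-rich, hydrogen-bonded aryl ketone, so it should give 27 with all four stereocentres unchanged.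

**Compound list**

1 | 4-(4-hydroxyphenyl)-4-oxobutanoic acid | O=C(O)CCC(=O)c1ccc(O)cc1 | starting material
2 | benzyl bromide | BrCc1ccccc1 | starting material
3 | benzyl 4-[4-(benzyloxy)phenyl]-4-oxobutanoate | O=C(CCC(=O)c1ccc(OCc2ccccc2)cc1)OCc1ccccc1 | intermediate
4 | benzyl (4S)-4-[4-(benzyloxy)phenyl]-4-hydroxybutanoate | O=C(CC[C@H](O)c1ccc(OCc2ccccc2)cc1)OCc1ccccc1 | intermediate
5 | (5S)-5-[4-(benzyloxy)phenyl]oxolan-2-one | O=C1CC[C@@H](c2ccc(OCc3ccccc3)cc2)O1 | intermediate
6 | (5S)-5-[4-(benzyloxy)phenyl]-3-(phenylselanyl)oxolan-2-one (C3 epimers) | O=C1C([Se]c2ccccc2)C[C@@H](c2ccc(OCc3ccccc3)cc2)O1 | intermediate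
7 | (5S)-5-[4-(benzyloxy)phenyl]-3-(phenylseleninyl)oxolan-2-one | O=C1C([Se](=O)c2ccccc2)C[C@@H](c2ccc(OCc3ccccc3)cc2)O1 | intermediate
8 | (5S)-5-[4-(benzyloxy)phenyl]furan-2(5H)-one | O=C1C=C[C@@H](c2ccc(OCc3ccccc3)cc2)O1 | intermediate
9 | 2,4-bis(benzyloxy)benzaldehyde | O=Cc1ccc(OCc2ccccc2)cc1OCc1ccccc1 | starting material
10 | propane-1,3-dithiol | SCCCS | starting material
11 | 2-[2,4-bis(benzyloxy)phenyl]-1,3-dithiane | C1CSC(SC1)c1ccc(OCc2ccccc2)cc1OCc1ccccc1 | intermediate
12 | 4-(benzyloxy)benzyl bromide | BrCc1ccc(OCc2ccccc2)cc1 | starting material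
13 | {2-[2,4-bis(benzyloxy)phenyl]-1,3-dithian-2-yl}lithium | [Li]C1(SCCCS1)c1ccc(OCc2ccccc2)cc1OCc1ccccc1 | intermediate
14 | lithium (4S,5S)-5-[4-(benzyloxy)phenyl]-4-{2-[2,4-bis(benzyloxy)phenyl]-1,3-dithian-2-yl}-4,5-dihydrofuran-2-olate | C1CCSC(S1)(c1ccc(OCc2ccccc2)cc1OCc1ccccc1)[C@H]1C=C(O[Li])O[C@@H]1c1ccc(OCc2ccccc2)cc1 | intermediate
15 | (3S,4S,5S)-3-[4-(benzyloxy)benzyl]-5-[4-(benzyloxy)phenyl]-4-{2-[2,4-bis(benzyloxy)phenyl]-1,3-dithian-2-yl}oxolan-2-one | C1CCSC(S1)(c1ccc(OCc2ccccc2)cc1OCc1ccccc1)[C@H]1[C@H](Cc2ccc(OCc3ccccc3)cc2)C(=O)O[C@@H]1c1ccc(OCc2ccccc2)cc1 | intermediate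
16 | (3S,4S,5S)-3-[4-(benzyloxy)benzyl]-5-[4-(benzyloxy)phenyl]-4-{2-[2,4-bis(benzyloxy)phenyl]-1,3-dithian-2-yl}oxolan-2-ol (anomer mixture) | C1CCSC(S1)(c1ccc(OCc2ccccc2)cc1OCc1ccccc1)[C@H]1[C@H](Cc2ccc(OCc3ccccc3)cc2)C(O)O[C@@H]1c1ccc(OCc2ccccc2)cc1 | intermediate
17 | benzenesulfinic acid | O=S(O)c1ccccc1 | starting material
18 | oxocarbenium ion of 16 (C5 cationic, C=O+) as its benzenesulfinate ion pair | C1CCSC(S1)(c1ccc(OCc2ccccc2)cc1OCc1ccccc1)[C@H]1[C@H](Cc2ccc(OCc3ccccc3)cc2)C=[O+][C@@H]1c1ccc(OCc2ccccc2)cc1.[O-]S(=O)c1ccccc1 | intermediate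
19 | (3S,4S,5S)-3-[4-(benzyloxy)benzyl]-5-[4-(benzyloxy)phenyl]-4-{2-[2,4-bis(benzyloxy)phenyl]-1,3-dithian-2-yl}-2-(phenylsulfonyl)oxolane (anomer mixture) | C1CCSC(S1)(c1ccc(OCc2ccccc2)cc1OCc1ccccc1)[C@H]1[C@H](Cc2ccc(OCc3ccccc3)cc2)C(S(=O)(=O)c2ccccc2)O[C@@H]1c1ccc(OCc2ccccc2)cc1 | intermediate
20 | 4-bromobenzene-1,3-diol | Oc1ccc(Br)c(O)c1 | starting material
21 | 2,4-bis(benzyloxy)-1-bromobenzene | Brc1ccc(OCc2ccccc2)cc1OCc1ccccc1 | intermediate
22 | [2,4-bis(benzyloxy)phenyl]lithium | [Li]c1ccc(OCc2ccccc2)cc1OCc1ccccc1 | intermediate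
23 | [2,4-bis(benzyloxy)phenyl]zinc bromide | Br[Zn]c1ccc(OCc2ccccc2)cc1OCc1ccccc1 | intermediate
24 | oxocarbenium ion of 19 (C5 cationic, C=O+) as its [2,4-bis(benzyloxy)phenyl](bromo)(benzenesulfinato)zincate ion pair | C1CCSC(S1)(c1ccc(OCc2ccccc2)cc1OCc1ccccc1)[C@H]1[C@H](Cc2ccc(OCc3ccccc3)cc2)C=[O+][C@@H]1c1ccc(OCc2ccccc2)cc1.Br[Zn-](OS(=O)c1ccccc1)c1ccc(OCc2ccccc2)cc1OCc1ccccc1 | intermediate
25 | 2-[2,4-bis(benzyloxy)phenyl]-2-{(2S,3S,4S,5R)-4-[4-(benzyloxy)benzyl]-2-[4-(benzyloxy)phenyl]-5-[2,4-bis(benzyloxy)phenyl]oxolan-3-yl}-1,3-dithiane | C1CCSC(S1)(c1ccc(OCc2ccccc2)cc1OCc1ccccc1)[C@H]1[C@H](Cc2ccc(OCc3ccccc3)cc2)[C@H](c2ccc(OCc3ccccc3)cc2OCc2ccccc2)O[C@@H]1c1ccc(OCc2ccccc2)cc1 | intermediate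
26 | [2,4-bis(benzyloxy)phenyl]{(2S,3S,4S,5R)-4-[4-(benzyloxy)benzyl]-2-[4-(benzyloxy)phenyl]-5-[2,4-bis(benzyloxy)phenyl]oxolan-3-yl}methanone | O=C(c1ccc(OCc2ccccc2)cc1OCc1ccccc1)[C@H]1[C@H](Cc2ccc(OCc3ccccc3)cc2)[C@H](c2ccc(OCc3ccccc3)cc2OCc2ccccc2)O[C@@H]1c1ccc(OCc2ccccc2)cc1 | intermediate
27 | (2,4-dihydroxyphenyl)[(2S,3S,4S,5R)-5-(2,4-dihydroxyphenyl)-4-(4-hydroxybenzyl)-2-(4-hydroxyphenyl)oxolan-3-yl]methanone | O=C(c1ccc(O)cc1O)[C@H]1[C@H](Cc2ccc(O)cc2)[C@H](c2ccc(O)cc2O)O[C@@H]1c1ccc(O)cc1 | target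

**Summary**

Total step count: 11. Longest linear sequence: 9 steps (1, 2, 3, 5, 6, 7, 9, 10, 11).

**Steps most likely to fail**

Step 5. The process at risk is proton transfer from the acidic, benzylic and vinylogous C–H at the aryl-bearing carbon of 8 to carbanion 13 or enolate 14. This would erode the enantiomeric purity and return isomerised butenolide; slow addition caused by the ortho-benzyloxy group of 13 adds to the risk. The fallback is a base-free acyl radical route that sets out from 21 and 8 and comes back at 15. Bromine–lithium exchange of 21 (n-BuLi, THF, −78 °C) and acylation with diethyl oxalate should give ethyl 2-[2,4-bis(benzyloxy)phenyl]-2-oxoacetate F1, which is saponified (LiOH, THF/H2O) to 2-[2,4-bis(benzyloxy)phenyl]-2-oxoacetic acid F2. Visible-light decarboxylative acyl radical conjugate addition (Giese reaction) of F2 to 8 with Ir[dF(CF3)ppy]2(dtbbpy)PF6, 2,4,6-collidine, DMSO and blue LEDs should give, by radical attack anti to the aryl group, (4S,5S)-4-[2,4-bis(benzyloxy)benzoyl]-5-[4-(benzyloxy)phenyl]oxolan-2-one F3. Dithioketalisation with 10 and BF3·OEt2 in CH2Cl2 should give (4S,5S)-5-[4-(benzyloxy)phenyl]-4-{2-[2,4-bis(benzyloxy)phenyl]-1,3-dithian-2-yl}oxolan-2-one F4. Deprotonation of F4 with LiN(SiMe3)2 in THF at −78 °C regenerates enolate 14, which is benzylated by 12 anti to the dithianyl group as in step 5 to rejoin the route at 15.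

Step 9. The processes at risk are slow ionisation and slow aryl transfer at the hindered anomeric carbon, competing elimination of sulfinate to a 2,3-dihydrofuran, and loss of facial selectivity at C5. The fallback replaces the organometallic nucleophile by a π-nucleophile; it sets out from 16 and comes back at 25. Acetylation of 16 (Ac2O, pyridine, DMAP, CH2Cl2) should give (3S,4S,5S)-3-[4-(benzyloxy)benzyl]-5-[4-(benzyloxy)phenyl]-4-{2-[2,4-bis(benzyloxy)phenyl]-1,3-dithian-2-yl}oxolan-2-yl acetate F5. Friedel–Crafts C-arylation of F5 with purchased 1,3-bis(benzyloxy)benzene (c1cc(OCc2ccccc2)cc(OCc2ccccc2)c1) and BF3·OEt2 in CH2Cl2 at −78 °C, quenched cold to keep kinetic control, should give 25. The arene should react at its 4-position (para to one ether, ortho to the other), and the same inside attack on the oxocarbenium ion should set C5.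

Step 11. The processes at risk are over-reduction (hydrogenolysis of the two benzylic C–O bonds of the ring, or reduction of the aryl ketone) and catalyst poisoning by sulfur residues from step 10. The fallback is a non-reductive Lewis-acid dealkylation that sets out from 26 and ends at 27: BCl3 with pentamethylbenzene as benzyl cation scavenger in CH2Cl2 at −78 °C, then methanol quench. It makes no new compound on the way.

**Further compounds**

F1 | step 5 | ethyl 2-[2,4-bis(benzyloxy)phenyl]-2-oxoacetate | CCOC(=O)C(=O)c1ccc(OCc2ccccc2)cc1OCc1ccccc1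
F2 | step 5 | 2-[2,4-bis(benzyloxy)phenyl]-2-oxoacetic acid | OC(=O)C(=O)c1ccc(OCc2ccccc2)cc1OCc1ccccc1
F3 | step 5 | (4S,5S)-4-[2,4-bis(benzyloxy)benzoyl]-5-[4-(benzyloxy)phenyl]oxolan-2-one | O=C(c1ccc(OCc2ccccc2)cc1OCc1ccccc1)[C@H]1CC(=O)O[C@@H]1c1ccc(OCc2ccccc2)cc1
F4 | step 5 | (4S,5S)-5-[4-(benzyloxy)phenyl]-4-{2-[2,4-bis(benzyloxy)phenyl]-1,3-dithian-2-yl}oxolan-2-one | C1CCSC(S1)(c1ccc(OCc2ccccc2)cc1OCc1ccccc1)[C@H]1CC(=O)O[C@@H]1c1ccc(OCc2ccccc2)cc1
F5 | step 9 | (3S,4S,5S)-3-[4-(benzyloxy)benzyl]-5-[4-(benzyloxy)phenyl]-4-{2-[2,4-bis(benzyloxy)phenyl]-1,3-dithian-2-yl}oxolan-2-yl acetate (anomer mixture) | C1CCSC(S1)(c1ccc(OCc2ccccc2)cc1OCc1ccccc1)[C@H]1[C@H](Cc2ccc(OCc3ccccc3)cc2)C(OC(C)=O)O[C@@H]1c1ccc(OCc2ccccc2)cc1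
F0 | step 11 | none | none
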